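**Retrosynthetic overview**
1. Target 17 ⇐ 16 by O‑demethylation (BBr3); 16 ⇐ 15 by quinone‑to‑hydroquinone reduction.
2. 15 ⇐ 13 + 8: the inter‑ring C–O bond comes from oxa‑Michael addition–elimination of the phenoxide of 13 on bromanil 8.
3. Ring B (8) is built from acyclic material. Its C–C framework is made by the intermolecular Claisen condensation of two molecules of diethyl succinate 1 (then Dieckmann closure) to give 3, followed by decarboxylation to 5 and halogenative aromatisation, perbromination and oxidation.
4. Ring A (13) is bought aromatic: 4‑(benzyloxy)phenol 9 is 2,6‑dibrominated, O‑methylated, debenzylated and brominated once ortho to the freed OH.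
5. Ring order: the ring B carbocycle is closed first (step 1); ring A is never formed (commercial arene); the two rings are joined in step 8.

Assumption: the target has no stereocentre and no isolable atropisomer (its SMILES carries no stereo descriptor), so it is made as the single achiral compound and no stereocontrol is needed.

**Route**

Step 1
Reactants: 1 diethyl succinate (two molecules)
Product: 3 diethyl 2,5-dioxocyclohexane-1,4-dicarboxylate (diethyl succinylsuccinate; stable bis-enol form), via triethyl 3-oxopentane-1,2,5-tricarboxylate 2 (not isolated)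
Conditions: NaOEt (2 equiv per ester), EtOH, reflux, 24 h; then 2 N H2SO4, 0 °C
Reagents that add atoms: none
Why: Intermolecular Claisen condensation of the enolate of one succinate on an ester carbonyl of a second, then Dieckmann closure of the acyclic keto triester, driven by formation of the doubly stabilised bis-enolate; the enolic product has no stereocentre.

Step 2
Reactants: 3 diethyl 2,5-dioxocyclohexane-1,4-dicarboxylate
Product: 5 cyclohexane-1,4-dione, via 2,5-dioxocyclohexane-1,4-dicarboxylic acid 4 (not isolated)
Conditions: H2O, 185–195 °C, sealed pressure vessel, 15 min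
Reagents that add atoms: none
Why: Hydrolysis of both β-keto esters followed by thermal decarboxylation of the β-keto acids through the usual six-membered transition state.

Step 3
Reactants: 5 cyclohexane-1,4-dione
Product: 8 bromanil (2,3,5,6-tetrabromocyclohexa-2,5-diene-1,4-dione), via hydroquinone 6 (not isolated), via tetrabromohydroquinone 7 (not isolated)
Conditions: Br2 (5.5 equiv), AcOH, 20 → 90 °C; then conc. HNO3, 90 °C; H2O, filter
Reagents that add atoms: bromine, BrBr
Why: Halogenative aromatisation (acid-catalysed α-bromination, dehydrobromination and enolisation of the enedione) gives hydroquinone, four electrophilic aromatic brominations fill the ring and HNO3 oxidises the hydroquinone to the quinone; every partly brominated or partly oxidised species funnels to the same product.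

Step 4
Reactants: 9 4-(benzyloxy)phenol
Product: 10 4-(benzyloxy)-2,6-dibromophenol
Conditions: Br2 (2.05 equiv), NaOAc (2.2 equiv), AcOH, 15 °C → rt
Reagents that add atoms: bromine, BrBr
Why: Electrophilic aromatic bromination directed by the free OH to its two ortho positions (para is blocked); the acetate buffer traps HBr so the benzyl ether survives.

Step 5
Reactants: 10 4-(benzyloxy)-2,6-dibromophenol
Product: 11 5-(benzyloxy)-1,3-dibromo-2-methoxybenzene
Conditions: MeI (1.5 equiv), K2CO3 (2 equiv), DMF, rt → 40 °C
Reagents that add atoms: iodomethane, CI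
Why: Williamson O-methylation of the acidic 2,6-dibromophenol; the small electrophile tolerates the two ortho bromines.

Step 6
Reactants: 11 5-(benzyloxy)-1,3-dibromo-2-methoxybenzene
Product: 12 3,5-dibromo-4-methoxyphenol
Conditions: BCl3 (2 equiv), pentamethylbenzene (3 equiv), CH2Cl2, –78 °C; then aq. work-up
Reagents that add atoms: none
Why: Lewis-acid debenzylation with a non-basic cation scavenger (Friedel–Crafts capture of the benzyl cation) cleaves the benzyl ether at –78 °C while leaving the methyl ether and the C–Br bonds, which hydrogenolysis would not spare.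

Step 7
Reactants: 12 3,5-dibromo-4-methoxyphenol
Product: 13 2,3,5-tribromo-4-methoxyphenol
Conditions: NBS (1.0 equiv, added in portions), i-Pr2NH (10 mol%), CH2Cl2, 0 °C → rt
Reagents that add atoms: N-bromosuccinimide, O=C1CCC(=O)N1Br
Why: Amine-catalysed ortho-selective electrophilic bromination of a para-blocked phenol; the two open ortho sites are equivalent and the first bromine deactivates the ring towards a second.

Step 8
Reactants: 13 2,3,5-tribromo-4-methoxyphenol; 8 bromanil (2.5 equiv)
Product: 15 2,3,5-tribromo-6-(2,3,5-tribromo-4-methoxyphenoxy)cyclohexa-2,5-diene-1,4-dione, via sodium 2,3,5-tribromo-4-methoxyphenoxide 14 (not isolated)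
Conditions: 13, NaH (1.0 equiv), THF, 0 °C; add slowly to 8 in THF, –40 → 0 °C; AcOH quench
Reagents that add atoms: none
Why: Oxa-Michael addition of the phenoxide oxygen to a β-carbon of the doubly activated haloquinone followed by loss of bromide from the adduct enolate (addition–elimination); slow inverse addition to excess 8 at low temperature holds the reaction at mono-substitution, and no stereocentre is formed.

Step 9
Reactants: 15 2,3,5-tribromo-6-(2,3,5-tribromo-4-methoxyphenoxy)cyclohexa-2,5-diene-1,4-dione
Product: 16 2,3,5-tribromo-6-(2,3,5-tribromo-4-methoxyphenoxy)benzene-1,4-diol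
Conditions: Na2S2O4 (3 equiv), EtOAc/H2O, rt, 15 min, N2
Reagents that add atoms: none
Why: Dithionite reduction of a quinone to its hydroquinone is fast and leaves aryl bromides and both ether bonds untouched.

Step 10
Reactants: 16 2,3,5-tribromo-6-(2,3,5-tribromo-4-methoxyphenoxy)benzene-1,4-diol
Product: 17 2,3,5-tribromo-6-(2,3,5-tribromo-4-hydroxyphenoxy)benzene-1,4-diol (target)
Conditions: BBr3 (5 equiv), CH2Cl2, –78 °C → rt, 12 h; ice-water, work-up kept acidic, N2
Reagents that add atoms: none
Why: Lewis-acid O-demethylation of the hindered aryl methyl ether (SN2 of bromide on the O-methyl of the borate complex) spares the diaryl ether and the C–Br bonds, and the acidic work-up avoids base-induced cyclisation of the ortho-hydroxy/ortho′-bromo diaryl ether to a dibenzodioxin.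

**Compound list**
1 | diethyl succinate | CCOC(=O)CCC(=O)OCC | starting material
2 | triethyl 3-oxopentane-1,2,5-tricarboxylate (racemic, enolisable; present as its sodium enolate) | CCOC(=O)CCC(=O)C(CC(=O)OCC)C(=O)OCC | intermediate
3 | diethyl 2,5-dioxocyclohexane-1,4-dicarboxylate, drawn as its bis-enol diethyl 2,5-dihydroxycyclohexa-1,4-diene-1,4-dicarboxylate | CCOC(=O)C1=C(O)CC(C(=O)OCC)=C(O)C1 | intermediate
4 | 2,5-dioxocyclohexane-1,4-dicarboxylic acid, drawn as its bis-enol | OC(=O)C1=C(O)CC(C(O)=O)=C(O)C1 | intermediate
5 | cyclohexane-1,4-dione | O=C1CCC(=O)CC1 | intermediate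
6 | hydroquinone (benzene-1,4-diol) | Oc1ccc(O)cc1 | intermediate
7 | tetrabromohydroquinone (2,3,5,6-tetrabromobenzene-1,4-diol) | Oc1c(Br)c(Br)c(O)c(Br)c1Br | intermediate
8 | bromanil (2,3,5,6-tetrabromocyclohexa-2,5-diene-1,4-dione) | O=C1C(Br)=C(Br)C(=O)C(Br)=C1Br | intermediate
9 | 4-(benzyloxy)phenol | Oc1ccc(OCc2ccccc2)cc1 | starting material
10 | 4-(benzyloxy)-2,6-dibromophenol | Oc1c(Br)cc(OCc2ccccc2)cc1Br | intermediate
11 | 5-(benzyloxy)-1,3-dibromo-2-methoxybenzene | COc1c(Br)cc(OCc2ccccc2)cc1Br | intermediate
12 | 3,5-dibromo-4-methoxyphenol | COc1c(Br)cc(O)cc1Br | intermediate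
13 | 2,3,5-tribromo-4-methoxyphenol | COc1c(Br)cc(O)c(Br)c1Br | intermediate
14 | sodium 2,3,5-tribromo-4-methoxyphenoxide | COc1c(Br)cc([O-])c(Br)c1Br.[Na+] | intermediate
15 | 2,3,5-tribromo-6-(2,3,5-tribromo-4-methoxyphenoxy)cyclohexa-2,5-diene-1,4-dione | O=C1C(Br)=C(Br)C(=O)C(Oc2cc(Br)c(OC)c(Br)c2Br)=C1Br | intermediate
16 | 2,3,5-tribromo-6-(2,3,5-tribromo-4-methoxyphenoxy)benzene-1,4-diol | Oc1c(Br)c(Br)c(O)c(Oc2cc(Br)c(OC)c(Br)c2Br)c1Br | intermediate
17 | 2,3,5-tribromo-6-(2,3,5-tribromo-4-hydroxyphenoxy)benzene-1,4-diol (achiral) | Oc1c(Br)cc(Oc2c(O)c(Br)c(Br)c(O)c2Br)c(Br)c1Br | target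

**Summary**
Total step count: 10. Longest linear sequence: 7 steps (9 → 10 → 11 → 12 → 13 → 15 → 16 → 17); the ring B branch (1 → 3 → 5 → 8) adds 3 steps.

**Three steps most likely to fail, each with a fallback**

Step 8 (mono-substitution of bromanil). The risks are a second substitution to the 2,5-bis(aryloxy)quinone, electron transfer, and C- instead of O-attack. The fallback sets out from 13 and comes back at 15. Copper-mediated Chan–Lam O-arylation of 13 with 2,5-dimethoxyphenylboronic acid (Cu(OAc)2, pyridine, 4 Å MS, CH2Cl2, air, rt) gives 1,3,4-tribromo-5-(2,5-dimethoxyphenoxy)-2-methoxybenzene F1. Oxidative demethylation of its electron-rich dimethoxy ring with CAN (MeCN/H2O, 0 °C) gives 2-(2,3,5-tribromo-4-methoxyphenoxy)cyclohexa-2,5-diene-1,4-dione F2. Exhaustive bromination of the three quinone C–H positions (excess Br2, AcOH, 60 °C, addition/dehydrobromination; the deactivated ring A is inert) then gives 15.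

Step 3 (one-pot aromatisation, perbromination and oxidation of 5). The risk is an incompletely brominated or incompletely aromatised mixture. The fallback sets out from 5 and comes back at 8. It separates the events: catalytic dehydrogenation (10% Pd/C, diglyme, 190 °C, N2 sweep) gives hydroquinone 6, this time isolated and purified. Compound 6 is then perbrominated (Br2, AcOH) and oxidised (HNO3) through 7 to 8 under the classical conditions. New compounds on the way: none F0.

Step 7 (single ortho-bromination of 12). The risk is over-bromination to the tetrabromo phenol. The fallback sets out from 11 and comes back at 13. Regiospecific deprotonative magnesiation of 11 at the ring C–H flanked by Br and OBn (TMPMgCl·LiCl, 1.1 equiv, THF, –20 °C) makes exactly one aryl anion. Quenching with 1,2-dibromotetrachloroethane gives 1-(benzyloxy)-2,3,5-tribromo-4-methoxybenzene F3. Debenzylation with BCl3/pentamethylbenzene (CH2Cl2, –78 °C) then gives 13.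

**Further compounds**
F1 | step 8 | 1,3,4-tribromo-5-(2,5-dimethoxyphenoxy)-2-methoxybenzene | COc1ccc(OC)c(Oc2cc(Br)c(OC)c(Br)c2Br)c1
F2 | step 8 | 2-(2,3,5-tribromo-4-methoxyphenoxy)cyclohexa-2,5-diene-1,4-dione | O=C1C=CC(=O)C(Oc2cc(Br)c(OC)c(Br)c2Br)=C1
F0 | step 3 | none | none
F3 | step 7 | 1-(benzyloxy)-2,3,5-tribromo-4-methoxybenzene | COc1c(Br)cc(OCc2ccccc2)c(Br)c1Br
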